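How far has the flask gone at 10 d: what share of its substrate charge has become target, and what stands in the rest?

| setting | east | north-west | north-east | flask |
|---|---|---|---|---|
| substrate | 0.35 M | 0.55 M | 0.25 M | 0.25 M |
| partner | 0.625 M | 0.625 M | 0.31 M | 0.625 M |
| protic impurity | 0.025 M | 0.025 M | 0.025 M | 0.0250 M |
| remark | run made earlier | run made earlier | run made earlier |  |
| time |  |  |  | 10 d |

- east (time / d: target / %, open intermediate / %): 2.50: 24.7, 15.5; 5.00: 49.2, 8.7; 8.00: 67.0, 5.6; 10.0: 73.8, 4.9
- north-west (time / d: target / %, open intermediate / %): 2.50: 23.5, 14.0; 5.00: 44.9, 12.9; 8.00: 62.1, 7.4; 10.0: 69.8, 8.0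
- north-east (time / d: target / %, open intermediate / %): 0.833: 1.3, 20.7; 1.67: 6.7, 20.4; 4.00: 24.5, 14.6; 10.0: 52.2, 10.6

(readings scatter by 1 percentage point)

- the numbers in the tables scatter with a standard deviation of 1 percentage point

1. concentration of target at 10 d, in M
2. concentration of open intermediate at 10 d, in M
3. concentration of substrate at 10 d, in M
4. concentration of second intermediate at 10 d, in M

East is the simulated run that looks nearly the same as the flask: both hold partner at 0.625 M and protic impurity at 0.0250 M, and they differ in substrate, 0.35 M against 0.25 M. In east at 10.0 d target is the larger share of the charge, so this reckoning follows the smaller one, the unfinished share: the part of the substrate charge not yet target. Its clearing rate is an apparent first-order constant, the logarithm of one over the unfinished share, divided by the time.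

The readings at 10.0 d give 0.134 d⁻¹ for east and 0.120 d⁻¹ for north-west, which holds substrate at 0.55 M. Scaled linearly to the flask's lower charge, that difference becomes a correction of 0.00710 d⁻¹. The clearing rate of the flask therefore reckons as 0.141 d⁻¹, a time constant of 7.09 d.

The reckoned rate of the flask stands close to the rate read for east because the correction is small beside east's own rate. North-east has the flask's substrate charge but about half its partner, and its reading at 10.0 d gives 0.0738 d⁻¹, about half the reckoned rate.

Over 10 d the reckoned rate leaves 24.4 % of the flask's charge unfinished, hence target at 75.6 %. The runs carry readings of target and open intermediate, none of substrate or second intermediate, so this reckoning stops at target.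

The forecast, made from the same runs, puts target at 0.192 M, above this reckoning's 0.189 M, open intermediate at 0.011 M, substrate at 0.024 M and second intermediate at 0.023 M, and calls the split of the last two “the least certain part”.

The flask gives target 0.194 M, open intermediate 0.0110 M, substrate 0.0451 M and second intermediate 0.406 M.

    substrate ⇌ open intermediate (K = 0.320, k = 4.30 × 10⁻⁴ min⁻¹)
    partner → second intermediate (k = 6.10 × 10⁻⁴ min⁻¹)
    open intermediate + second intermediate → target (k = 0.00130 L mol⁻¹ min⁻¹)
    partner + protic impurity → quenched reagent (k = 0.0190 L mol⁻¹ min⁻¹)
    partner → decomposition product (k = 3.10 × 10⁻⁷ min⁻¹)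

In the flask, target stands at 77.6 % of the substrate charge, 2 points above the reckoned 75.6 %. The reckoned clearing rate carries over to the same flask stopped at 4.0 d, all amounts held. There 0.141 d⁻¹ leaves 56.9 % unfinished, so target comes to 43.1 % of the charge. The flask stopped at that time holds 42.2 % of its charge as target.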